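**Plan**

- Numbering used in the text: C1 carries the aryl group, C2 the CH2OH, C3 the CHO, C4 is the vinylic CH, C4a/C8a are the ring-fusion carbons. The retrosynthesis first removes three O-benzyl groups, then cuts C3–CHO (carbonylation of an enol triflate).
- C4 is a lone CH between C3 and the arene carbon C4a. Cutting C3–C4 and C4–C4a deletes it and contracts the ring to a trans-2,3-disubstituted 3-arylindan-1-one.
- The indanone is cut at C2–CH2O (enolate alkylation), at the ring bond from the arene to the aryl-bearing carbon (conjugate addition of an aryl boronate) and at the chalcone C=C (aldol condensation of two syringyl units).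
- Forward: chalcone, five-membered ring, hydroxymethyl arm, one-carbon enlargement to the six-membered 2-tetralone, enol triflate, enal, debenzylation.
- Stereochemistry: C1 comes from the chiral ligand in the Rh-catalysed ring closure; C2 from alkylation of the indanone enolate anti to that aryl group; neither centre is touched afterwards.

Key step: step 8

Assumption: which antipode of the MonoPhos ligand in step 6 gives the (3S)-indanone cannot be fixed on paper for this substitution pattern; the route uses the antipode that does, to be settled by one small-scale run and correlation.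

Remark on names: systematic names use IUPAC locants. In the tetralone and dihydronaphthalene names, IUPAC C4, C3, C2 and C1 are C1, C2, C3 and C4 of the text numbering.

**Step 1**
Reactants: 1 acetosyringone
Product: 2 1-[4-(benzyloxy)-3,5-dimethoxyphenyl]ethan-1-one
Conditions: BnBr, K2CO3, DMF, 60 °C
Reagents that add atoms: benzyl bromide, BrCc1ccccc1
Why: Williamson ether synthesis, in which the carbonate-generated phenoxide is benzylated by SN2 while the methyl ketone is not enolised by this weak base.

**Step 2**
Reactants: 2 1-[4-(benzyloxy)-3,5-dimethoxyphenyl]ethan-1-one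
Product: 3 1-[4-(benzyloxy)-2-bromo-3,5-dimethoxyphenyl]ethan-1-one
Conditions: NBS, MeCN, 0 °C → rt
Reagents that add atoms: N-bromosuccinimide, O=C1CCC(=O)N1Br
Why: Electrophilic aromatic bromination at one of the two equivalent free ring positions (ortho to one methoxy, para to the other); polar acid-free NBS/MeCN conditions favour ring over side-chain bromination, and the first bromine deactivates and crowds the ring against a second.

**Step 3**
Reactants: 4 syringaldehyde
Product: 5 4-(benzyloxy)-3,5-dimethoxybenzaldehyde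
Conditions: BnBr, K2CO3, DMF, 60 °C
Reagents that add atoms: benzyl bromide, BrCc1ccccc1
Why: Williamson ether synthesis of the hindered phenoxide with a reactive benzylic halide, the non-enolisable aldehyde being inert to carbonate.

**Step 4**
Reactants: 3 1-[4-(benzyloxy)-2-bromo-3,5-dimethoxyphenyl]ethan-1-one; 5 4-(benzyloxy)-3,5-dimethoxybenzaldehyde
Product: 6 (E)-1-[4-(benzyloxy)-2-bromo-3,5-dimethoxyphenyl]-3-[4-(benzyloxy)-3,5-dimethoxyphenyl]prop-2-en-1-one
Conditions: NaOH (aq.), EtOH–THF, rt
Reagents that add atoms: none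
Why: Claisen–Schmidt condensation in which only the ketone can enolise and only the aldehyde can accept, with E1cB dehydration of the aldol giving the conjugated E-enone.

**Step 5**
Reactants: 6 bromochalcone
Product: 7 (E)-1-[4-(benzyloxy)-3,5-dimethoxy-2-(4,4,5,5-tetramethyl-1,3,2-dioxaborolan-2-yl)phenyl]-3-[4-(benzyloxy)-3,5-dimethoxyphenyl]prop-2-en-1-one
Conditions: B2pin2, Pd2(dba)3 (cat.), SPhos (cat.), KOAc, dioxane, 90 °C
Reagents that add atoms: bis(pinacolato)diboron, CC1(C)OB(OC1(C)C)B1OC(C)(C)C(C)(C)O1
Why: Miyaura borylation, in which a bulky electron-rich biarylphosphine allows oxidative addition and boryl transfer at the di-ortho-substituted bromide while acetate is too weak a base to affect the enone.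

**Step 6**
Reactants: 7 boryl chalcone
Product: 8 (3S)-5-(benzyloxy)-3-[4-(benzyloxy)-3,5-dimethoxyphenyl]-4,6-dimethoxy-2,3-dihydro-1H-inden-1-one
Conditions: [RhCl(C2H4)2]2 (cat.), MonoPhos (cat., antipode giving 3S), aq. K3PO4, toluene, rt → 50 °C
Reagents that add atoms: none
Why: Rhodium-catalysed asymmetric intramolecular 1,4-addition (Hayashi–Miyaura type), in which boron-to-rhodium transmetalation, enantioface-selective insertion of the enone into the aryl–Rh bond and protonolysis of the rhodium enolate close the five-membered ring and set C3 under control of the chiral ligand.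

**Step 7**
Reactants: 8 (3S)-3-arylindanone; 9 benzyl chloromethyl ether
Product: 10 (2S,3S)-5-(benzyloxy)-2-[(benzyloxy)methyl]-3-[4-(benzyloxy)-3,5-dimethoxyphenyl]-4,6-dimethoxy-2,3-dihydro-1H-inden-1-one (trans)
Conditions: LiHMDS, THF, −78 °C; then BOMCl, −78 → −30 °C
Reagents that add atoms: benzyl chloromethyl ether (9), ClCOCc1ccccc1
Why: Enolate alkylation in which the lithium enolate in THF reacts at carbon with the chloromethyl ether on the face anti to the C3 aryl group, so C2 is set trans by substrate control, and C3 is untouched because the enolate is not deprotonated a second time at −78 °C.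

**Step 8**
Reactants: 10 trans-indanone; 11 trimethylsilyldiazomethane
Product: 13 (3S,4S)-6-(benzyloxy)-3-[(benzyloxy)methyl]-4-[4-(benzyloxy)-3,5-dimethoxyphenyl]-5,7-dimethoxy-3,4-dihydronaphthalen-2(1H)-one, via C4-silyl ketone 12 (not isolated)
Conditions: TMSCHN2, BF3·OEt2, CH2Cl2, −78 → −20 °C; then 1 M HCl, THF, 0 °C
Reagents that add atoms: trimethylsilyldiazomethane (11), C[Si](C)(C)C=[N+]=[N-]
Why: BF3 activates the indanone carbonyl, the diazo carbon of 11 adds to it, and the β-oxido diazonium loses N2 as the ring aryl carbon C7a (C4a of the target) shifts from the carbonyl carbon to the new carbon, forming C4–C4a and C3–C4 at once and leaving α-silyl ketone 12; this is the Lewis-acid-promoted Tiffeneau–Demjanov-type homologation of aryl ketones with trimethylsilyldiazomethane, a known way from 1-indanones to 2-tetralones. The six-membered ring arises by ring enlargement through a 1,2-aryl shift that inserts one carbon into the carbonyl–arene bond, not by a cyclisation. No stereocentre of the product is created: C1 and C2 take no part in the shift and keep their trans arrangement, the cold Lewis-acidic conditions and brief dilute-acid work-up do not enolise C2, and the silyl-bearing carbon of 12 becomes a CH2 on protodesilylation. The step needs migration of the aryl carbon and not of the alkyl carbon C2; the arene is electron-rich with the benzyloxy group para to the migrating carbon (phenonium-like transition state), whereas C2 is more hindered and inductively deactivated by its β-benzyloxy group. The silyl group of 12 shields the new, more reactive ketone from a second homologation until work-up.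

**Step 9**
Reactants: 13 2-tetralone
Product: 14 (3S,4S)-6-(benzyloxy)-3-[(benzyloxy)methyl]-4-[4-(benzyloxy)-3,5-dimethoxyphenyl]-5,7-dimethoxy-3,4-dihydronaphthalen-2-yl trifluoromethanesulfonate
Conditions: KHMDS, THF, −78 °C; then PhNTf2, −78 → 0 °C
Reagents that add atoms: N-phenylbis(trifluoromethanesulfonimide), O=S(=O)(N(c1ccccc1)S(=O)(=O)C(F)(F)F)C(F)(F)F
Why: Regioselective enolisation and O-triflation, in which the base removes the far more acidic, unhindered benzylic C4 proton to give the arene-conjugated enolate, so the C2 centre is neither epimerised nor set up for β-elimination.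

**Step 10**
Reactants: 14 enol triflate; 15 carbon monoxide
Product: 16 (3R,4S)-6-(benzyloxy)-3-[(benzyloxy)methyl]-4-[4-(benzyloxy)-3,5-dimethoxyphenyl]-5,7-dimethoxy-3,4-dihydronaphthalene-2-carbaldehyde
Conditions: Pd(OAc)2 (cat.), dppp (cat.), CO (1 atm), Et3SiH, Et3N, DMF, 70 °C
Reagents that add atoms: carbon monoxide (15), [C-]#[O+]
Why: Palladium-catalysed reductive carbonylation (formylation) of an enol triflate, by oxidative addition, CO insertion to the acyl-palladium, hydride transfer from the silane and reductive elimination of the enal, with the alkene position fixed by the triflate.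

**Step 11**
Reactants: 16 tribenzyl enal
Product: 17 (3R,4S)-6-hydroxy-4-(4-hydroxy-3,5-dimethoxyphenyl)-3-(hydroxymethyl)-5,7-dimethoxy-3,4-dihydronaphthalene-2-carbaldehyde (target, 1S,2R in the text numbering)
Conditions: BCl3, pentamethylbenzene, CH2Cl2, −78 → −40 °C; MeOH quench
Reagents that add atoms: none
Why: Lewis-acid debenzylation with a cation scavenger, in which BCl3 cleaves the two aryl and the one primary alkyl benzyl ether at low temperature and pentamethylbenzene traps the benzyl cations by Friedel–Crafts alkylation, sparing the methyl ethers, the enal, the styrenyl double bond (which excludes hydrogenolysis) and both stereocentres.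

**Compound list**

1 | acetosyringone | CC(=O)c1cc(OC)c(O)c(OC)c1 | starting material
2 | 1-[4-(benzyloxy)-3,5-dimethoxyphenyl]ethan-1-one | CC(=O)c1cc(OC)c(OCc2ccccc2)c(OC)c1 | intermediate
3 | 1-[4-(benzyloxy)-2-bromo-3,5-dimethoxyphenyl]ethan-1-one | CC(=O)c1cc(OC)c(OCc2ccccc2)c(OC)c1Br | intermediate
4 | syringaldehyde | COc1cc(C=O)cc(OC)c1O | starting material
5 | 4-(benzyloxy)-3,5-dimethoxybenzaldehyde | COc1cc(C=O)cc(OC)c1OCc1ccccc1 | intermediate
6 | (E)-1-[4-(benzyloxy)-2-bromo-3,5-dimethoxyphenyl]-3-[4-(benzyloxy)-3,5-dimethoxyphenyl]prop-2-en-1-one | COc1cc(/C=C/C(=O)c2cc(OC)c(OCc3ccccc3)c(OC)c2Br)cc(OC)c1OCc1ccccc1 | intermediate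
7 | (E)-1-[4-(benzyloxy)-3,5-dimethoxy-2-(4,4,5,5-tetramethyl-1,3,2-dioxaborolan-2-yl)phenyl]-3-[4-(benzyloxy)-3,5-dimethoxyphenyl]prop-2-en-1-one | COc1cc(/C=C/C(=O)c2cc(OC)c(OCc3ccccc3)c(OC)c2B4OC(C)(C)C(C)(C)O4)cc(OC)c1OCc1ccccc1 | intermediate
8 | (3S)-5-(benzyloxy)-3-[4-(benzyloxy)-3,5-dimethoxyphenyl]-4,6-dimethoxy-2,3-dihydro-1H-inden-1-one | COc1cc([C@H]2c3c(cc(OC)c(OCc4ccccc4)c3OC)C(=O)C2)cc(OC)c1OCc1ccccc1 | intermediate
9 | benzyl chloromethyl ether | ClCOCc1ccccc1 | starting material
10 | (2S,3S)-5-(benzyloxy)-2-[(benzyloxy)methyl]-3-[4-(benzyloxy)-3,5-dimethoxyphenyl]-4,6-dimethoxy-2,3-dihydro-1H-inden-1-one (trans) | COc1cc([C@H]2c3c(cc(OC)c(OCc4ccccc4)c3OC)C(=O)[C@@H]2COCc2ccccc2)cc(OC)c1OCc1ccccc1 | intermediate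
11 | trimethylsilyldiazomethane | C[Si](C)(C)C=[N+]=[N-] | starting material
12 | (1RS,3S,4S)-6-(benzyloxy)-3-[(benzyloxy)methyl]-4-[4-(benzyloxy)-3,5-dimethoxyphenyl]-5,7-dimethoxy-1-(trimethylsilyl)-3,4-dihydronaphthalen-2(1H)-one (C4-silyl ketone, both epimers at the silyl-bearing carbon) | COc1cc([C@H]2c3c(cc(OC)c(OCc4ccccc4)c3OC)C([Si](C)(C)C)C(=O)[C@@H]2COCc2ccccc2)cc(OC)c1OCc1ccccc1 | intermediate
13 | (3S,4S)-6-(benzyloxy)-3-[(benzyloxy)methyl]-4-[4-(benzyloxy)-3,5-dimethoxyphenyl]-5,7-dimethoxy-3,4-dihydronaphthalen-2(1H)-one | COc1cc([C@H]2c3c(cc(OC)c(OCc4ccccc4)c3OC)CC(=O)[C@@H]2COCc2ccccc2)cc(OC)c1OCc1ccccc1 | intermediate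
14 | (3S,4S)-6-(benzyloxy)-3-[(benzyloxy)methyl]-4-[4-(benzyloxy)-3,5-dimethoxyphenyl]-5,7-dimethoxy-3,4-dihydronaphthalen-2-yl trifluoromethanesulfonate | COc1cc([C@H]2c3c(cc(OC)c(OCc4ccccc4)c3OC)C=C(OS(=O)(=O)C(F)(F)F)[C@@H]2COCc2ccccc2)cc(OC)c1OCc1ccccc1 | intermediate
15 | carbon monoxide | [C-]#[O+] | starting material
16 | (3R,4S)-6-(benzyloxy)-3-[(benzyloxy)methyl]-4-[4-(benzyloxy)-3,5-dimethoxyphenyl]-5,7-dimethoxy-3,4-dihydronaphthalene-2-carbaldehyde | COc1cc([C@H]2c3c(cc(OC)c(OCc4ccccc4)c3OC)C=C(C=O)[C@@H]2COCc2ccccc2)cc(OC)c1OCc1ccccc1 | intermediate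
17 | (3R,4S)-6-hydroxy-4-(4-hydroxy-3,5-dimethoxyphenyl)-3-(hydroxymethyl)-5,7-dimethoxy-3,4-dihydronaphthalene-2-carbaldehyde | COc1cc([C@H]2c3c(cc(OC)c(O)c3OC)C=C(C=O)[C@@H]2CO)cc(OC)c1O | target

**Step count**

Total: 11 steps. Longest linear sequence: 10 steps (steps 1, 2, 4, 5, 6, 7, 8, 9, 10, 11, from acetosyringone); step 3 is a one-step side branch.

**Steps most likely to fail**

Step 8. Addition of the diazoalkane to a hindered, electron-rich aryl ketone may be slow. Migration of the alkyl carbon C2 may compete with the aryl shift. Lewis-acid-induced loss of benzyl alcohol from the β-benzyloxy ketone, or a second homologation, may erode the material. Fallback: setting out from indanone 10, Wittig methylenation (Ph3PCH3Br, KOtBu, THF, 0 °C → rt) should give (2R,3S)-5-(benzyloxy)-2-[(benzyloxy)methyl]-3-[4-(benzyloxy)-3,5-dimethoxyphenyl]-4,6-dimethoxy-1-methylidene-2,3-dihydro-1H-indene F1. Oxidative rearrangement of this alkene with [hydroxy(tosyloxy)iodo]benzene in 95% MeOH at rt is the known Wittig–ring-expansion route from 1-benzocycloalkanones to 2-benzocycloalkanones: iodine(III) adds to the methylidene carbon, the aryl carbon shifts onto it with loss of iodobenzene, and the ketal hydrolyses. This comes back to the route at tetralone 13.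

Step 10. Hydride transfer to the vinylpalladium may outrun CO insertion at the crowded enol triflate, so that the triflate is simply reduced; Pd–H-mediated double-bond migration is a second possibility. Fallback: setting out from enol triflate 14, alkoxycarbonylation (Pd(OAc)2, PPh3, CO, MeOH, Et3N, DMF, 60 °C) should give methyl (3R,4S)-6-(benzyloxy)-3-[(benzyloxy)methyl]-4-[4-(benzyloxy)-3,5-dimethoxyphenyl]-5,7-dimethoxy-3,4-dihydronaphthalene-2-carboxylate F2. DIBAL-H reduction (CH2Cl2, −78 °C) should then give [(3R,4S)-6-(benzyloxy)-3-[(benzyloxy)methyl]-4-[4-(benzyloxy)-3,5-dimethoxyphenyl]-5,7-dimethoxy-3,4-dihydronaphthalen-2-yl]methanol F3. Oxidation of this allylic alcohol with MnO2 (CH2Cl2, rt) comes back to the route at enal 16.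

Step 6. Boron-to-rhodium transmetalation at the di-ortho-substituted boronate may be slow, so that protodeboronation competes, and the enantioselectivity may drop with the ortho-methoxy group next to the reacting carbon. Fallback: setting out from bromochalcone 6 (which also bypasses step 5), a palladium-catalysed asymmetric reductive Heck cyclisation (Pd(OAc)2, chiral MeO-BIPHEP-type bisphosphine, HCO2Na, DMF, 80 °C) should close the five-membered ring. It proceeds by oxidative addition, aryl insertion at the enone β-carbon and hydride capture of the palladium enolate. It comes back to the route at indanone 8 without any new compound (F0).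

**Further compounds**

F1 | step 8 | (2R,3S)-5-(benzyloxy)-2-[(benzyloxy)methyl]-3-[4-(benzyloxy)-3,5-dimethoxyphenyl]-4,6-dimethoxy-1-methylidene-2,3-dihydro-1H-indene | COc1cc([C@H]2c3c(cc(OC)c(OCc4ccccc4)c3OC)C(=C)[C@@H]2COCc2ccccc2)cc(OC)c1OCc1ccccc1
F2 | step 10 | methyl (3R,4S)-6-(benzyloxy)-3-[(benzyloxy)methyl]-4-[4-(benzyloxy)-3,5-dimethoxyphenyl]-5,7-dimethoxy-3,4-dihydronaphthalene-2-carboxylate | COc1cc([C@H]2c3c(cc(OC)c(OCc4ccccc4)c3OC)C=C(C(=O)OC)[C@@H]2COCc2ccccc2)cc(OC)c1OCc1ccccc1
F3 | step 10 | [(3R,4S)-6-(benzyloxy)-3-[(benzyloxy)methyl]-4-[4-(benzyloxy)-3,5-dimethoxyphenyl]-5,7-dimethoxy-3,4-dihydronaphthalen-2-yl]methanol | COc1cc([C@H]2c3c(cc(OC)c(OCc4ccccc4)c3OC)C=C(CO)[C@@H]2COCc2ccccc2)cc(OC)c1OCc1ccccc1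
F0 | step 6 | none | none
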